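**Retrosynthetic overview**
- The target is epicatechin-(4β→8)-catechin-(4α→8)-catechin whose lower 3-OH carries an (S)-1-hydroxy-6-oxocyclohex-2-ene-1-carbonyl group. The last disconnections are the silyl ethers and the ester; the acid is carried as a Birch-derived methyl dienol ether, so its carbocycle comes from methyl 2-methoxybenzoate without a ring closure.
- Key disconnection: the pyran ring of the upper unit (O1, C2, C3, C4, C4a, C8a) is opened to an o-quinone methide heterodiene O1=C8a–C4a=C4 and a (Z)-2-arylvinyl acetate that supplies C2=C3 (hetero-Diels–Alder).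
- Enabling feature: O1 is a phloroglucinol-ring oxygen ortho to C4, and C4 is doubly benzylic (upper ring A and C8 of the middle unit), so a C4 carbinol ionises to a stabilised heterodiene. C2 carries a 4-oxygenated aryl group, so the enol acetate reacts as a styrene.
- The C4 carbinol comes from an 8-lithiated catechin-(4α→8)-catechin dimer (Friedel–Crafts coupling of two catechin units) and a salicylaldehyde.
- Ring order: all six benzene rings, the two lower pyran rings and the carbocycle come ready-made from the starting materials. The upper pyran ring is the only ring closed (step 13); a staged exchange of benzyl for silyl ethers, esterification and global deprotection follow.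

Key step: step 13

Assumption: the (R)-phosphoramide in step 13 and the (+)-oxaziridine in step 21 are taken as the ones whose sense of induction gives the drawn configurations; if either sense is opposite, the enantiomeric catalyst or reagent is used and nothing else changes. Abbreviations: Bn = benzyl, TBS = tert-butyldimethylsilyl, TES = triethylsilyl.

**Route**

Step 1
Reactants: 1 (+)-catechin
Product: 2 5,7,3',4'-tetra-O-benzyl-(+)-catechin (2R,3S)
Conditions: BnBr (4.4 equiv), K2CO3, DMF, 0 °C to rt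
Reagents that add atoms: benzyl bromide, BrCc1ccccc1
Why: Williamson etherification, in which the four phenols are alkylated by K2CO3/BnBr while the C3 secondary alcohol is not deprotonated and no stereocentre is touched.

Step 2
Reactants: 2 5,7,3',4'-tetra-O-benzyl-(+)-catechin
Product: 3 5,7,3',4'-tetra-O-benzyl-3-O-(triethylsilyl)-(+)-catechin
Conditions: Et3SiCl, imidazole, DMF, rt
Reagents that add atoms: chlorotriethylsilane, CC[Si](Cl)(CC)CC
Why: Imidazole-promoted silyl ether formation on the only free hydroxyl gives a group that should survive Lewis acid at −78 °C, carbonate, alkyllithium and hydrogenolysis, yet is later cleaved selectively beside tert-butyldimethylsilyl ethers.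

Step 3
Reactants: 2 5,7,3',4'-tetra-O-benzyl-(+)-catechin
Product: 4 8-bromo-5,7,3',4'-tetra-O-benzyl-(+)-catechin
Conditions: N-bromosuccinimide (1.0 equiv), CH2Cl2, −78 to 0 °C
Reagents that add atoms: N-bromosuccinimide, O=C1CCC(=O)N1Br
Why: Electrophilic aromatic bromination goes to C8, the most accessible nucleophilic carbon of the phloroglucinol ring, and the bromine then caps C8 against self-condensation and serves as the lithiation handle.

Step 4
Reactants: 4 8-bromo-5,7,3',4'-tetra-O-benzyl-(+)-catechin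
Product: 5 (2R,3S,4S)-8-bromo-5,7,3',4'-tetra-O-benzyl-4-(2-ethoxyethoxy)flavan-3-ol (4β ether; 2,3-trans; 3,4-cis)
Conditions: 2,3-dichloro-5,6-dicyano-1,4-benzoquinone (2 equiv), 2-ethoxyethanol, CH2Cl2, rt
Reagents that add atoms: 2-ethoxyethanol, CCOCCO
Why: Benzylic oxidation by the quinone (hydride abstraction from C4 to a cation stabilised by the 5- and 7-oxygens) with capture by the alcohol on the face away from the 2-aryl group, a standard entry to flavan C4 electrophiles; the C4 configuration is erased again in step 6.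

Step 5
Reactants: 5 the 4β-(2-ethoxyethoxy) alcohol
Product: 6 3-O-acetate of 5
Conditions: Ac2O, 4-(dimethylamino)pyridine (cat.), pyridine, rt
Reagents that add atoms: acetic anhydride, CC(=O)OC(C)=O
Why: Nucleophile-catalysed acylation installs the 3-acetate that acts as the participating group in the next step.

Step 6
Reactants: 6 the 3-O-acetyl-4-(2-ethoxyethoxy) electrophile; 3 the 3-O-triethylsilyl nucleophile (1.5 equiv)
Product: 7 protected dimer: middle unit 8-bromo-3-O-acetyl-tetra-O-benzylcatechin joined 4α→8 (3,4-trans) to lower unit 3-O-triethylsilyl-tetra-O-benzylcatechin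
Conditions: Me3SiOTf (0.5 equiv), CH2Cl2, −78 °C
Reagents that add atoms: none
Why: Lewis-acid Friedel–Crafts (SN1) interflavan coupling, in which the C4 cation is bridged on its β face by the 3-acetoxy group so that C8 of 3 attacks from the α face and sets the 3,4-trans (4α→8) centre, while the bromine on 6 prevents oligomerisation.

Step 7
Reactants: 7 protected dimer (middle 3-O-acetate)
Product: 8 protected dimer with free middle 3-OH
Conditions: K2CO3, MeOH/THF, rt
Reagents that add atoms: none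
Why: Zemplén-type transesterification removes the acetate, which would not survive tert-butyllithium, without touching the triethylsilyl ether or the aryl bromide.

Step 8
Reactants: 8 protected dimer with free middle 3-OH
Product: 9 protected dimer with middle 3-O-tert-butyldimethylsilyl ether
Conditions: t-BuMe2SiOTf, 2,6-lutidine, CH2Cl2, 0 °C to rt
Reagents that add atoms: tert-butyldimethylsilyl triflate, CC(C)(C)[Si](C)(C)OS(=O)(=O)C(F)(F)F
Why: Silyl triflate silylation of the hindered secondary alcohol gives an ether inert to organolithium, to the Brønsted acid of step 13 and to hydrogenolysis.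

Step 9
Reactants: 10 2,4,6-trihydroxybenzaldehyde
Product: 11 2,4-bis(benzyloxy)-6-hydroxybenzaldehyde
Conditions: BnBr (2.0 equiv), K2CO3, DMF, rt
Reagents that add atoms: benzyl bromide, BrCc1ccccc1
Why: Selective Williamson benzylation, in which the hydroxyl hydrogen-bonded to the formyl group is the least nucleophilic and stays free.

Step 10
Reactants: 9 protected 8-bromo dimer; 11 2,4-bis(benzyloxy)-6-hydroxybenzaldehyde (1.5 equiv)
Product: 14 o-hydroxybenzhydrol (9 with Br replaced by CH(OH)-[2-hydroxy-4,6-bis(benzyloxy)phenyl]; both carbinol epimers), via 8-lithio dimer 12 (not isolated), via sodium phenoxide of the aldehyde 13 (not isolated)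
Conditions: 9, t-BuLi (2.1 equiv), THF, −78 °C; then 13 (from 11, NaH, THF, 0 °C), −78 to −20 °C; cold aq NH4Cl; used without chromatography on acidic media
Reagents that add atoms: none
Why: Bromine–lithium exchange followed by 1,2-addition of the aryllithium to the aldehyde (its phenol masked as the sodium salt) forges the C4–C8 bond between the future upper unit and the middle unit, and the new carbinol centre, formed as a mixture of epimers, is erased in step 13.

Step 11
Reactants: 15 3,4-bis(benzyloxy)benzaldehyde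
Product: 16 1,2-bis(benzyloxy)-4-ethynylbenzene
Conditions: dimethyl (1-diazo-2-oxopropyl)phosphonate, K2CO3, MeOH/THF, rt
Reagents that add atoms: dimethyl (1-diazo-2-oxopropyl)phosphonate, CC(=O)C(=[N+]=[N-])P(=O)(OC)OC
Why: Seyferth–Gilbert homologation (Bestmann–Ohira variant) converts the aldehyde into the terminal alkyne under mild base.

Step 12
Reactants: 16 1,2-bis(benzyloxy)-4-ethynylbenzene
Product: 17 (Z)-2-[3,4-bis(benzyloxy)phenyl]ethenyl acetate
Conditions: AcOH (1.5 equiv), Ru(2-methylallyl)2(dppb) (2 mol %; dppb = Ph2P(CH2)4PPh2), toluene, 45 °C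
Reagents that add atoms: acetic acid, CC(=O)O
Why: Ruthenium-catalysed anti-Markovnikov hydro-acyloxylation of a terminal alkyne (through a vinylidene) should deliver the Z enol ester, which fixes the cis relation later needed between C2 and C3.

Step 13
Reactants: 14 o-hydroxybenzhydrol; 17 (Z)-enol acetate (3 equiv)
Product: 19 protected trimer: upper unit 3-O-acetyl-5,7,3',4'-tetra-O-benzylepicatechin (2,3-cis; 3,4-trans) joined 4β→8 to the middle unit of the dimer (middle 3-O-TBS; lower 3-O-TES; twelve benzyl ethers), via o-quinone methide 18 (not isolated)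
Conditions: (R)-3,3'-bis(2,4,6-triisopropylphenyl)-1,1'-binaphthyl-2,2'-diyl N-triflylphosphoramide (10 mol %), 4 Å molecular sieves, toluene, −40 °C
Reagents that add atoms: none
Why: Proposed new method: the phosphoramide ionises the doubly benzylic carbinol of 14 to the o-quinone methide 18 (heterodiene O1=C8a–C4a=C4) held as a hydrogen-bonded chiral ion pair, and the Z enol acetate 17 adds as the 2π partner in an inverse-demand hetero-Diels–Alder reaction; because acetoxy is only a weak donor the alkene reacts as a 4-alkoxystyrene, its acetoxy-bearing carbon bonding to C4 and its benzylic carbon to O1. The closest known reaction type is the chiral phosphoric acid or N-triflylphosphoramide catalysed [4+2] cycloaddition of o-hydroxybenzhydryl alcohols with styrenes and enecarbamates to 2,4-disubstituted chromans; an enol ester has not been shown in this role. The pyran ring closes by [4+2] cycloaddition, an asynchronous suprafacial addition in which C3–C4 forms slightly ahead of O1–C2. C2 and C3 are set cis by transfer of the Z alkene geometry, C4 is set trans to C3 because the acetoxy-bearing carbon approaches with its substituent anti to the bulky 8-flavanyl group on the methide carbon (exo mode), and the absolute sense of all three is set by the chiral counter-anion, which shields one face of 18 and should override the remote stereocentres of the two lower units. The step needs regioselectivity, which the para-benzyloxy group of the styrene secures, and ionisation at the new carbinol only, which the free ortho phenol and the low temperature secure while the interflavan bond and the silyl ethers stay intact.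

Step 14
Reactants: 19 protected trimer (upper 3-O-acetate)
Product: 20 protected trimer with free upper 3-OH
Conditions: K2CO3, MeOH/THF, 40 °C
Reagents that add atoms: none
Why: Base-catalysed methanolysis of the secondary acetate, to which silyl and benzyl ethers are stable.

Step 15
Reactants: 20 protected trimer with free upper 3-OH
Product: 21 protected trimer with upper 3-O-TBS (upper and middle 3-O-TBS; lower 3-O-TES; twelve benzyl ethers)
Conditions: t-BuMe2SiOTf (3 equiv), 2,6-lutidine, CH2Cl2, 0 °C to rt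
Reagents that add atoms: tert-butyldimethylsilyl triflate, CC(C)(C)[Si](C)(C)OS(=O)(=O)C(F)(F)F
Why: Silyl triflate silylation of the hindered secondary alcohol is done while all phenols are still benzylated, so that the upper 3-oxygen is capped as a robust ether and only the lower 3-O-triethylsilyl position remains addressable later.

Step 16
Reactants: 21 protected trimer with upper 3-O-TBS
Product: 22 dodecaphenol (upper and middle 3-O-TBS; lower 3-O-TES)
Conditions: H2 (1 atm), Pd(OH)2 on carbon, THF/EtOAc, rt; kept under argon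
Reagents that add atoms: none
Why: Heterogeneous hydrogenolysis of the twelve aryl benzyl ethers is done before the cyclohexadiene ester is introduced, because that unit would not survive hydrogen, and silyl ethers and interflavan bonds are inert in an aprotic medium.

Step 17
Reactants: 22 dodecaphenol
Product: 25 hexa-O-TBS derivative silylated on the six ring A hydroxyls (three free catechols; upper and middle 3-O-TBS; lower 3-O-TES), via tris(phenylboronate) 23 (not isolated), via hexa-O-TBS tris(phenylboronate) 24 (not isolated)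
Conditions: PhB(OH)2 (3.1 equiv), 4 Å molecular sieves, MeCN, rt, then evaporation; t-BuMe2SiOTf (8 equiv), 2,6-lutidine, CH2Cl2/DMF, 0 °C to rt; then pinacol (5 equiv), MeOH, rt; argon throughout
Reagents that add atoms: tert-butyldimethylsilyl triflate, CC(C)(C)[Si](C)(C)OS(=O)(=O)C(F)(F)F
Why: Transient cyclic boronate protection of the three catechols (only the ortho-dihydroxy rings B can close a five-membered 1,3,2-dioxaborole, the meta-disposed ring A hydroxyls cannot), silylation of the six remaining phenols with the silyl triflate, and release of the catechols by transesterification with pinacol, which is the known use of a boronic ester as a temporary 1,2-diol protecting group.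

Step 18
Reactants: 25 ring A hexa-O-TBS derivative with three free catechols
Product: 26 tetradeca-O-TBS trimer (twelve aryl, upper 3-O and middle 3-O silyl ethers; lower 3-O-TES)
Conditions: t-BuMe2SiOTf (9 equiv), 2,6-lutidine, CH2Cl2/DMF, 0 °C to rt, argon
Reagents that add atoms: tert-butyldimethylsilyl triflate, CC(C)(C)[Si](C)(C)OS(=O)(=O)C(F)(F)F
Why: Silyl triflate silylation of the six catechol hydroxyls, the only free hydroxyls left, completes the exchange of benzyl for silyl so that the final deprotection is non-reductive, and the triethylsilyl ether is untouched.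

Step 19
Reactants: 26 tetradeca-O-TBS trimer
Product: 27 tetradeca-O-TBS trimer with free lower 3-OH
Conditions: pyridinium p-toluenesulfonate, MeOH/CH2Cl2, 0 °C to rt
Reagents that add atoms: none
Why: Acid-catalysed solvolysis differentiates silyl ethers by bulk, cleaving the secondary triethylsilyl ether while aryl and secondary tert-butyldimethylsilyl ethers are stable to this mild acid.

Step 20
Reactants: 28 methyl 2-methoxybenzoate
Product: 29 methyl 2-methoxycyclohexa-2,5-diene-1-carboxylate (racemic)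
Conditions: Li (2.5 equiv), NH3(l)/THF, t-BuOH (1.5 equiv), −78 °C; then NH4Cl
Reagents that add atoms: none
Why: Birch reduction of a benzoate ester gives the 1,4-dihydro compound with the methoxy-bearing carbon kept in the enol ether double bond, a masked β-keto ester that carries the target carbocycle without any ring closure.

Step 21
Reactants: 29 methyl 2-methoxycyclohexa-2,5-diene-1-carboxylate
Product: 31 methyl (S)-1-hydroxy-2-methoxycyclohexa-2,5-diene-1-carboxylate, via potassium dienolate 30 (not isolated)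
Conditions: KN(SiMe3)2 (1.1 equiv), THF, −78 °C; then (+)-(2R,8aS)-(camphorsulfonyl)oxaziridine (1.3 equiv), −78 °C; aq NH4Cl
Reagents that add atoms: (+)-(camphorsulfonyl)oxaziridine, CC1(C)[C@@H]2CC[C@]13CS(=O)(=O)N4O[C@@]34C2
Why: Asymmetric enolate hydroxylation with an enantiopure N-sulfonyloxaziridine (Davis oxidation), in which the cross-conjugated dienolate is oxygenated at the α-carbon and the reagent differentiates the enolate faces to give the S tertiary alcohol, whose enantiopurity can be raised by crystallisation.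

Step 22
Reactants: 31 methyl (S)-1-hydroxy-2-methoxycyclohexa-2,5-diene-1-carboxylate
Product: 32 methyl (S)-2-methoxy-1-[(triethylsilyl)oxy]cyclohexa-2,5-diene-1-carboxylate
Conditions: Et3SiOTf, 2,6-lutidine, CH2Cl2, −78 to 0 °C
Reagents that add atoms: triethylsilyl triflate, CC[Si](CC)(CC)OS(=O)(=O)C(F)(F)F
Why: Silyl triflate protection of the tertiary alcohol prevents self-acylation in step 24.

Step 23
Reactants: 32 the silylated methyl ester
Product: 33 (S)-2-methoxy-1-[(triethylsilyl)oxy]cyclohexa-2,5-diene-1-carboxylic acid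
Conditions: LiOH, THF/MeOH/H2O, 40 °C; then aq NaH2PO4 to pH 5, 0 °C, extraction; used at once
Reagents that add atoms: lithium hydroxide, [Li+].[OH-]
Why: Saponification of the methyl ester, to which the enol ether and the silyl ether are stable, with the acid liberated cold at pH 5 as is usual for Birch-derived methoxydiene acids.

Step 24
Reactants: 27 trimer with free lower 3-OH; 33 the silylated acid (2 equiv)
Product: 35 fully silylated ester (lower 3-O acylated by 33), via acid chloride 34 (not isolated)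
Conditions: 33, 1-chloro-N,N,2-trimethylprop-1-en-1-amine, CH2Cl2, 0 °C to rt; then 27, Et3N, 4-(dimethylamino)pyridine, CH2Cl2, rt to 40 °C
Reagents that add atoms: none
Why: Esterification through the acid chloride, made under neutral conditions with the α-chloroenamine, and nucleophile-catalysed acyl transfer to the only free hydroxyl; no stereocentre is involved.

Step 25
Reactants: 35 fully silylated ester
Product: 36 target
Conditions: 48% aq HF (large excess), MeCN/THF, 0 °C to rt, argon, plastic vessel; pH 6 buffer; reversed-phase chromatography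
Reagents that add atoms: water, O
Why: Fluoride-mediated desilylation and acid hydrolysis of the methyl enol ether in one pot (protonation at C3 of the dienol ether and hydration release the 6-oxo group with the isolated double bond left in place) under non-reductive, non-basic conditions that the β-keto ester, its alkene and the interflavan bonds should survive.

**Compound list**

1 | (+)-catechin | O[C@H]1Cc2c(O)cc(O)cc2O[C@@H]1c1ccc(O)c(O)c1 | starting material
2 | 5,7,3',4'-tetra-O-benzyl-(+)-catechin | O[C@H]1Cc2c(OCc7ccccc7)cc(OCc7ccccc7)cc2O[C@@H]1c1ccc(OCc7ccccc7)c(OCc7ccccc7)c1 | intermediate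
3 | 5,7,3',4'-tetra-O-benzyl-3-O-(triethylsilyl)-(+)-catechin | CC[Si](CC)(CC)O[C@H]1Cc2c(OCc7ccccc7)cc(OCc7ccccc7)cc2O[C@@H]1c1ccc(OCc7ccccc7)c(OCc7ccccc7)c1 | intermediate
4 | 8-bromo-5,7,3',4'-tetra-O-benzyl-(+)-catechin | O[C@H]1Cc2c(OCc7ccccc7)cc(OCc7ccccc7)c(Br)c2O[C@@H]1c1ccc(OCc7ccccc7)c(OCc7ccccc7)c1 | intermediate
5 | (2R,3S,4S)-8-bromo-5,7,3',4'-tetra-O-benzyl-4-(2-ethoxyethoxy)flavan-3-ol | O[C@H]1[C@@H](OCCOCC)c2c(OCc7ccccc7)cc(OCc7ccccc7)c(Br)c2O[C@@H]1c1ccc(OCc7ccccc7)c(OCc7ccccc7)c1 | intermediate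
6 | 3-O-acetate of 5 | CC(=O)O[C@H]1[C@@H](OCCOCC)c2c(OCc7ccccc7)cc(OCc7ccccc7)c(Br)c2O[C@@H]1c1ccc(OCc7ccccc7)c(OCc7ccccc7)c1 | intermediate
7 | protected dimer, middle unit 8-bromo-3-O-acetyl, 4α→8, lower unit 3-O-TES, eight benzyl ethers | CC[Si](CC)(CC)O[C@H]1Cc2c(OCc7ccccc7)cc(OCc7ccccc7)c([C@@H]3c4c(OCc7ccccc7)cc(OCc7ccccc7)c(Br)c4O[C@H](c4ccc(OCc7ccccc7)c(OCc7ccccc7)c4)[C@H]3OC(C)=O)c2O[C@@H]1c1ccc(OCc7ccccc7)c(OCc7ccccc7)c1 | intermediate
8 | protected dimer with free middle 3-OH | CC[Si](CC)(CC)O[C@H]1Cc2c(OCc7ccccc7)cc(OCc7ccccc7)c([C@@H]3c4c(OCc7ccccc7)cc(OCc7ccccc7)c(Br)c4O[C@H](c4ccc(OCc7ccccc7)c(OCc7ccccc7)c4)[C@H]3O)c2O[C@@H]1c1ccc(OCc7ccccc7)c(OCc7ccccc7)c1 | intermediate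
9 | protected dimer with middle 3-O-TBS | CC[Si](CC)(CC)O[C@H]1Cc2c(OCc7ccccc7)cc(OCc7ccccc7)c([C@@H]3c4c(OCc7ccccc7)cc(OCc7ccccc7)c(Br)c4O[C@H](c4ccc(OCc7ccccc7)c(OCc7ccccc7)c4)[C@H]3O[Si](C)(C)C(C)(C)C)c2O[C@@H]1c1ccc(OCc7ccccc7)c(OCc7ccccc7)c1 | intermediate
10 | 2,4,6-trihydroxybenzaldehyde | O=Cc1c(O)cc(O)cc1O | starting material
11 | 2,4-bis(benzyloxy)-6-hydroxybenzaldehyde | O=Cc1c(O)cc(OCc2ccccc2)cc1OCc1ccccc1 | intermediate
12 | 8-lithio derivative of 9 | CC[Si](CC)(CC)O[C@H]1Cc2c(OCc7ccccc7)cc(OCc7ccccc7)c([C@@H]3c4c(OCc7ccccc7)cc(OCc7ccccc7)c([Li])c4O[C@H](c4ccc(OCc7ccccc7)c(OCc7ccccc7)c4)[C@H]3O[Si](C)(C)C(C)(C)C)c2O[C@@H]1c1ccc(OCc7ccccc7)c(OCc7ccccc7)c1 | intermediate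
13 | sodium 3,5-bis(benzyloxy)-2-formylphenoxide | [Na+].[O-]c1cc(OCc2ccccc2)cc(OCc2ccccc2)c1C=O | intermediate
14 | o-hydroxybenzhydrol: C8 of the middle unit bears CH(OH)[2-hydroxy-4,6-bis(benzyloxy)phenyl], carbinol epimers | CC[Si](CC)(CC)O[C@H]1Cc2c(OCc7ccccc7)cc(OCc7ccccc7)c([C@@H]3c4c(OCc7ccccc7)cc(OCc7ccccc7)c(C(O)c6c(OCc7ccccc7)cc(OCc7ccccc7)cc6O)c4O[C@H](c4ccc(OCc7ccccc7)c(OCc7ccccc7)c4)[C@H]3O[Si](C)(C)C(C)(C)C)c2O[C@@H]1c1ccc(OCc7ccccc7)c(OCc7ccccc7)c1 | intermediate
15 | 3,4-bis(benzyloxy)benzaldehyde | O=Cc1ccc(OCc2ccccc2)c(OCc2ccccc2)c1 | starting material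
16 | 1,2-bis(benzyloxy)-4-ethynylbenzene | C#Cc1ccc(OCc2ccccc2)c(OCc2ccccc2)c1 | intermediate
17 | (Z)-2-[3,4-bis(benzyloxy)phenyl]ethenyl acetate | CC(=O)O/C=C\c1ccc(OCc2ccccc2)c(OCc2ccccc2)c1 | intermediate
18 | o-quinone methide from 14 | CC[Si](CC)(CC)O[C@H]1Cc2c(OCc7ccccc7)cc(OCc7ccccc7)c([C@@H]3c4c(OCc7ccccc7)cc(OCc7ccccc7)c(C=C6C(OCc7ccccc7)=CC(OCc7ccccc7)=CC6=O)c4O[C@H](c4ccc(OCc7ccccc7)c(OCc7ccccc7)c4)[C@H]3O[Si](C)(C)C(C)(C)C)c2O[C@@H]1c1ccc(OCc7ccccc7)c(OCc7ccccc7)c1 | intermediate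
19 | protected trimer: upper 3-O-acetyl, middle 3-O-TBS, lower 3-O-TES, twelve benzyl ethers, 4β→8 and 4α→8 | CC[Si](CC)(CC)O[C@H]1Cc2c(OCc7ccccc7)cc(OCc7ccccc7)c([C@@H]3c4c(OCc7ccccc7)cc(OCc7ccccc7)c([C@H]5c6c(OCc7ccccc7)cc(OCc7ccccc7)cc6O[C@H](c6ccc(OCc7ccccc7)c(OCc7ccccc7)c6)[C@@H]5OC(C)=O)c4O[C@H](c4ccc(OCc7ccccc7)c(OCc7ccccc7)c4)[C@H]3O[Si](C)(C)C(C)(C)C)c2O[C@@H]1c1ccc(OCc7ccccc7)c(OCc7ccccc7)c1 | intermediate
20 | protected trimer with free upper 3-OH | CC[Si](CC)(CC)O[C@H]1Cc2c(OCc7ccccc7)cc(OCc7ccccc7)c([C@@H]3c4c(OCc7ccccc7)cc(OCc7ccccc7)c([C@H]5c6c(OCc7ccccc7)cc(OCc7ccccc7)cc6O[C@H](c6ccc(OCc7ccccc7)c(OCc7ccccc7)c6)[C@@H]5O)c4O[C@H](c4ccc(OCc7ccccc7)c(OCc7ccccc7)c4)[C@H]3O[Si](C)(C)C(C)(C)C)c2O[C@@H]1c1ccc(OCc7ccccc7)c(OCc7ccccc7)c1 | intermediate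
21 | protected trimer: upper and middle 3-O-TBS, lower 3-O-TES, twelve benzyl ethers | CC[Si](CC)(CC)O[C@H]1Cc2c(OCc7ccccc7)cc(OCc7ccccc7)c([C@@H]3c4c(OCc7ccccc7)cc(OCc7ccccc7)c([C@H]5c6c(OCc7ccccc7)cc(OCc7ccccc7)cc6O[C@H](c6ccc(OCc7ccccc7)c(OCc7ccccc7)c6)[C@@H]5O[Si](C)(C)C(C)(C)C)c4O[C@H](c4ccc(OCc7ccccc7)c(OCc7ccccc7)c4)[C@H]3O[Si](C)(C)C(C)(C)C)c2O[C@@H]1c1ccc(OCc7ccccc7)c(OCc7ccccc7)c1 | intermediate
22 | dodecaphenol: upper and middle 3-O-TBS, lower 3-O-TES | CC[Si](CC)(CC)O[C@H]1Cc2c(O)cc(O)c([C@@H]3c4c(O)cc(O)c([C@H]5c6c(O)cc(O)cc6O[C@H](c6ccc(O)c(O)c6)[C@@H]5O[Si](C)(C)C(C)(C)C)c4O[C@H](c4ccc(O)c(O)c4)[C@H]3O[Si](C)(C)C(C)(C)C)c2O[C@@H]1c1ccc(O)c(O)c1 | intermediate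
23 | tris(phenylboronate) of 22: the three catechols as 2-phenyl-1,3,2-benzodioxaboroles, six free ring A phenols | CC[Si](CC)(CC)O[C@H]1Cc2c(O)cc(O)c([C@@H]3c4c(O)cc(O)c([C@H]5c6c(O)cc(O)cc6O[C@H](c6ccc7OB(c8ccccc8)Oc7c6)[C@@H]5O[Si](C)(C)C(C)(C)C)c4O[C@H](c4ccc7OB(c8ccccc8)Oc7c4)[C@H]3O[Si](C)(C)C(C)(C)C)c2O[C@@H]1c1ccc2OB(c3ccccc3)Oc2c1 | intermediate
24 | hexa-O-TBS tris(phenylboronate): six ring A silyl ethers, three catechol boronates | CC[Si](CC)(CC)O[C@H]1Cc2c(O[Si](C)(C)C(C)(C)C)cc(O[Si](C)(C)C(C)(C)C)c([C@@H]3c4c(O[Si](C)(C)C(C)(C)C)cc(O[Si](C)(C)C(C)(C)C)c([C@H]5c6c(O[Si](C)(C)C(C)(C)C)cc(O[Si](C)(C)C(C)(C)C)cc6O[C@H](c6ccc7OB(c8ccccc8)Oc7c6)[C@@H]5O[Si](C)(C)C(C)(C)C)c4O[C@H](c4ccc7OB(c8ccccc8)Oc7c4)[C@H]3O[Si](C)(C)C(C)(C)C)c2O[C@@H]1c1ccc2OB(c3ccccc3)Oc2c1 | intermediate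
25 | ring A hexa-O-TBS derivative with three free catechols: upper and middle 3-O-TBS, lower 3-O-TES | CC[Si](CC)(CC)O[C@H]1Cc2c(O[Si](C)(C)C(C)(C)C)cc(O[Si](C)(C)C(C)(C)C)c([C@@H]3c4c(O[Si](C)(C)C(C)(C)C)cc(O[Si](C)(C)C(C)(C)C)c([C@H]5c6c(O[Si](C)(C)C(C)(C)C)cc(O[Si](C)(C)C(C)(C)C)cc6O[C@H](c6ccc(O)c(O)c6)[C@@H]5O[Si](C)(C)C(C)(C)C)c4O[C@H](c4ccc(O)c(O)c4)[C@H]3O[Si](C)(C)C(C)(C)C)c2O[C@@H]1c1ccc(O)c(O)c1 | intermediate
26 | tetradeca-O-TBS trimer with lower 3-O-TES | CC[Si](CC)(CC)O[C@H]1Cc2c(O[Si](C)(C)C(C)(C)C)cc(O[Si](C)(C)C(C)(C)C)c([C@@H]3c4c(O[Si](C)(C)C(C)(C)C)cc(O[Si](C)(C)C(C)(C)C)c([C@H]5c6c(O[Si](C)(C)C(C)(C)C)cc(O[Si](C)(C)C(C)(C)C)cc6O[C@H](c6ccc(O[Si](C)(C)C(C)(C)C)c(O[Si](C)(C)C(C)(C)C)c6)[C@@H]5O[Si](C)(C)C(C)(C)C)c4O[C@H](c4ccc(O[Si](C)(C)C(C)(C)C)c(O[Si](C)(C)C(C)(C)C)c4)[C@H]3O[Si](C)(C)C(C)(C)C)c2O[C@@H]1c1ccc(O[Si](C)(C)C(C)(C)C)c(O[Si](C)(C)C(C)(C)C)c1 | intermediate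
27 | tetradeca-O-TBS trimer with free lower 3-OH | O[C@H]1Cc2c(O[Si](C)(C)C(C)(C)C)cc(O[Si](C)(C)C(C)(C)C)c([C@@H]3c4c(O[Si](C)(C)C(C)(C)C)cc(O[Si](C)(C)C(C)(C)C)c([C@H]5c6c(O[Si](C)(C)C(C)(C)C)cc(O[Si](C)(C)C(C)(C)C)cc6O[C@H](c6ccc(O[Si](C)(C)C(C)(C)C)c(O[Si](C)(C)C(C)(C)C)c6)[C@@H]5O[Si](C)(C)C(C)(C)C)c4O[C@H](c4ccc(O[Si](C)(C)C(C)(C)C)c(O[Si](C)(C)C(C)(C)C)c4)[C@H]3O[Si](C)(C)C(C)(C)C)c2O[C@@H]1c1ccc(O[Si](C)(C)C(C)(C)C)c(O[Si](C)(C)C(C)(C)C)c1 | intermediate
28 | methyl 2-methoxybenzoate | COC(=O)c1ccccc1OC | starting material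
29 | methyl 2-methoxycyclohexa-2,5-diene-1-carboxylate (racemic) | COC(=O)C1C=CCC=C1OC | intermediate
30 | potassium dienolate of 29 | [K+].[O-]C(OC)=C1C=CCC=C1OC | intermediate
31 | methyl (S)-1-hydroxy-2-methoxycyclohexa-2,5-diene-1-carboxylate | COC1=CCC=C[C@@]1(O)C(=O)OC | intermediate
32 | methyl (S)-2-methoxy-1-[(triethylsilyl)oxy]cyclohexa-2,5-diene-1-carboxylate | COC1=CCC=C[C@@]1(O[Si](CC)(CC)CC)C(=O)OC | intermediate
33 | (S)-2-methoxy-1-[(triethylsilyl)oxy]cyclohexa-2,5-diene-1-carboxylic acid | COC1=CCC=C[C@@]1(O[Si](CC)(CC)CC)C(=O)O | intermediate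
34 | acid chloride of 33 | COC1=CCC=C[C@@]1(O[Si](CC)(CC)CC)C(Cl)=O | intermediate
35 | tetradeca-O-TBS trimer, lower 3-O-[(S)-2-methoxy-1-(triethylsilyloxy)cyclohexa-2,5-diene-1-carbonyl] | COC1=CCC=C[C@@]1(O[Si](CC)(CC)CC)C(=O)O[C@H]1Cc2c(O[Si](C)(C)C(C)(C)C)cc(O[Si](C)(C)C(C)(C)C)c([C@@H]3c4c(O[Si](C)(C)C(C)(C)C)cc(O[Si](C)(C)C(C)(C)C)c([C@H]5c6c(O[Si](C)(C)C(C)(C)C)cc(O[Si](C)(C)C(C)(C)C)cc6O[C@H](c6ccc(O[Si](C)(C)C(C)(C)C)c(O[Si](C)(C)C(C)(C)C)c6)[C@@H]5O[Si](C)(C)C(C)(C)C)c4O[C@H](c4ccc(O[Si](C)(C)C(C)(C)C)c(O[Si](C)(C)C(C)(C)C)c4)[C@H]3O[Si](C)(C)C(C)(C)C)c2O[C@@H]1c1ccc(O[Si](C)(C)C(C)(C)C)c(O[Si](C)(C)C(C)(C)C)c1 | intermediate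
36 | epicatechin-(4β→8)-catechin-(4α→8)-catechin, lower 3-O-[(S)-1-hydroxy-6-oxocyclohex-2-ene-1-carboxylate] | O=C1CCC=C[C@@]1(O)C(=O)O[C@H]1Cc2c(O)cc(O)c([C@@H]3c4c(O)cc(O)c([C@H]5c6c(O)cc(O)cc6O[C@H](c6ccc(O)c(O)c6)[C@@H]5O)c4O[C@H](c4ccc(O)c(O)c4)[C@H]3O)c2O[C@@H]1c1ccc(O)c(O)c1 | target

**Step count**

Total steps: 25. Longest linear sequence: 17 steps (1, 3, 4, 5, 6, 7, 8, 10, 13, 14, 15, 16, 17, 18, 19, 24, 25).

**Steps most likely to fail**

Step 13 (Proposed new method). What may go wrong: poor face selectivity of the cycloaddition against the remote stereocentres, endo instead of exo approach, loss of the alkene geometry through a stepwise ionic addition, or self-condensation of the quinone methide. The fallback sets out from 9 and comes back to the route at 19, using the chiral pool and the established cationic interflavan coupling. Compound 9 is debrominated (t-BuLi, THF, −78 °C; MeOH) to the C8–H dimer F1. Commercial (−)-epicatechin is benzylated (BnBr, K2CO3, DMF) to 5,7,3',4'-tetra-O-benzyl-(−)-epicatechin F2. This is oxidised at C4 with 2,3-dichloro-5,6-dicyano-1,4-benzoquinone and 2-ethoxyethanol to the 4β-(2-ethoxyethoxy) ether F3, which is acetylated (Ac2O, pyridine) to the 3-O-acetate F4. Me3SiOTf-catalysed Friedel–Crafts condensation of F4 with F1 (CH2Cl2, −78 °C) should give 19 directly, the flavan-4-yl cation being attacked trans to the 3-acetoxy group (4β) by C8 of the middle unit.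

Step 21. What may go wrong: low or opposite enantioface discrimination in the oxygen transfer to the dienolate, or oxygenation at a γ-carbon. The fallback sets out from 29 and comes back at 31, by racemic oxidation and classical resolution. Compound 29 is hydroxylated without induction (KN(SiMe3)2; racemic 3-phenyl-2-(phenylsulfonyl)oxaziridine) to the racemic hydroxy ester F5, which is saponified (LiOH, then pH 5) to the racemic hydroxy acid F6. Crystallisation with 1-phenylethylamine should give the ammonium salt of the (S)-acid F7 (the enantiomer of the amine is chosen so that it is this acid that crystallises). Cold acidification frees the (S)-hydroxy acid F8, and Me3SiCHN2 in MeOH/toluene returns 31.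

Step 10. What may go wrong: slow addition of the hindered aryllithium to the deactivated phenoxide aldehyde with competing protonation, and ionisation of the electron-rich benzhydrol during isolation. The fallback sets out from 9 and comes back at 14, by reversing the polarity of the two partners. Compound 9 is lithiated as before and formylated with N,N-dimethylformamide to the 8-carbaldehyde F9. Commercial 3,5-bis(benzyloxy)phenol is converted with EtMgBr into its bromomagnesium phenoxide F10, which should add to F9 through its ortho carbon in a magnesium-chelated, ortho-specific hydroxyalkylation (toluene, rt; aq NH4Cl) to give 14.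

Further compounds
F1 | step 13 | C8–H dimer (9 with H in place of Br) | CC[Si](CC)(CC)O[C@H]1Cc2c(OCc7ccccc7)cc(OCc7ccccc7)c([C@@H]3c4c(OCc7ccccc7)cc(OCc7ccccc7)cc4O[C@H](c4ccc(OCc7ccccc7)c(OCc7ccccc7)c4)[C@H]3O[Si](C)(C)C(C)(C)C)c2O[C@@H]1c1ccc(OCc7ccccc7)c(OCc7ccccc7)c1
F2 | step 13 | 5,7,3',4'-tetra-O-benzyl-(−)-epicatechin | O[C@@H]1Cc2c(OCc7ccccc7)cc(OCc7ccccc7)cc2O[C@@H]1c1ccc(OCc7ccccc7)c(OCc7ccccc7)c1
F3 | step 13 | 4β-(2-ethoxyethoxy) ether of F2 (2,3-cis, 3,4-trans) | O[C@@H]1[C@@H](OCCOCC)c2c(OCc7ccccc7)cc(OCc7ccccc7)cc2O[C@@H]1c1ccc(OCc7ccccc7)c(OCc7ccccc7)c1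
F4 | step 13 | 3-O-acetate of F3 | CC(=O)O[C@@H]1[C@@H](OCCOCC)c2c(OCc7ccccc7)cc(OCc7ccccc7)cc2O[C@@H]1c1ccc(OCc7ccccc7)c(OCc7ccccc7)c1
F5 | step 21 | racemic methyl 1-hydroxy-2-methoxycyclohexa-2,5-diene-1-carboxylate | COC1=CCC=CC1(O)C(=O)OC
F6 | step 21 | racemic 1-hydroxy-2-methoxycyclohexa-2,5-diene-1-carboxylic acid | COC1=CCC=CC1(O)C(O)=O
F7 | step 21 | 1-phenylethylammonium (S)-1-hydroxy-2-methoxycyclohexa-2,5-diene-1-carboxylate (one enantiomer of the amine, its stereochemistry not shown) | COC1=CCC=C[C@@]1(O)C([O-])=O.CC([NH3+])c1ccccc1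
F8 | step 21 | (S)-1-hydroxy-2-methoxycyclohexa-2,5-diene-1-carboxylic acid | COC1=CCC=C[C@@]1(O)C(O)=O
F9 | step 10 | 8-carbaldehyde of the protected dimer (9 with CHO in place of Br) | CC[Si](CC)(CC)O[C@H]1Cc2c(OCc7ccccc7)cc(OCc7ccccc7)c([C@@H]3c4c(OCc7ccccc7)cc(OCc7ccccc7)c(C=O)c4O[C@H](c4ccc(OCc7ccccc7)c(OCc7ccccc7)c4)[C@H]3O[Si](C)(C)C(C)(C)C)c2O[C@@H]1c1ccc(OCc7ccccc7)c(OCc7ccccc7)c1
F10 | step 10 | bromomagnesium 3,5-bis(benzyloxy)phenoxide | Br[Mg]Oc1cc(OCc2ccccc2)cc(OCc2ccccc2)c1
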